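**Analysis of the target**

The target 19 is a 2,3-dihydro-1-benzofuran. Ring A (C3a to C7a) carries a free hydroxyl at C4 and a 2-(4-hydroxyphenyl)ethyl chain at C6; the dihydrofuran ring carries a 4-hydroxyphenyl group at C2 and a 3,5-dihydroxyphenyl group at C3. C2 and C3 are the only stereocentres, both S, which places the two aryl groups trans. Trans is the more stable arrangement and C2 is an ionisable benzylic ether carbon, so C2 can be allowed to follow C3 and only C3 needs absolute control. The sensitive points are the five phenols (oxidation), the C2–O1 bond para to an oxygenated ring (heterolysis under acid, quinone methide formation under base), the three electron-rich rings (electrophilic halogenation) and the dihydrofuran, which loses both stereocentres if it is dehydrogenated to the benzofuran. The difficulty is that C3 is a doubly benzylic methine without a functional handle, attached to C3a, the ring A carbon lying between the two oxygenated carbons C4 and C7a. The strategy rests on the fact that O1–C7a=C3a–C4(OH) is the enol ether of a cyclohexane-1,3-dione whose central carbon is C3a. Ring A can therefore be carried as that dione, C2 and C3 can first be a cyclopropane spiro-fused at C3a, and O1–C2 is then made by strain-driven ring expansion.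

**Retrosynthetic reasoning**

19 to 18 to 17 (ester C–O, then three O–CH3 bonds). The five phenols are unmasked last. The methyl ethers are cut from 17 while the aryl ester is still in place, and the ester of 18 is cut afterwards. This order is deliberate: a 4-acyloxyphenyl group at C2 is a poor cation stabiliser, so the C2–O1 bond is shielded from the Lewis acid needed for dealkylation. The methyl ethers are kept because the commercial materials 10 and 1 already carry them.

17 to 14 (two hydrogens across C5–C6 of ring A). The phenol ring of 17 is traced back to the cyclohexenone of 14. In 14 the unit O1–C7a=C3a–C4=O is a vinylogous ester, that is an O-alkylated 1,3-dione, so the position of C3a between the two oxygens is fixed by constitution and not by an arene substitution. The forward step must dehydrogenate ring A only and must not touch C2–H, C3–H or the electron-rich rings. An enolate-based dehydrogenation is therefore preferred to halogenating or quinone oxidants.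

14 to 12 (cut O1–C2, join C2 to C3a). This is the retro-Cloke–Wilson step and the core of the plan. In 12 the future C2 and C3 are the two CH carbons of a trans-diaryl cyclopropane spiro-fused to the dione. Going forward, the strained bond from the spiro carbon to the carbon bearing the para-oxygenated ring ionises and the dione oxygen closes on it. The bond to the carbon bearing the 3,5-dimethoxyphenyl ring is never broken, so C3 is a spectator and C2 is set trans to it. The para oxygen is worn as a pivalate: a donor weak enough for 12 to be isolated, but still the better of the two rings at stabilising a benzylic cation.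

12 to 9 + 11 (both cyclopropane bonds to the spiro carbon). The cyclopropane is cut into the diazo dione 9 as carbene source and the trans-stilbene 11. Both aryl groups and both stereogenic carbons arrive in one piece, and the trans geometry of the alkene becomes the trans relation on the ring. The forward step has to choose the alkene face, because this is where C3 receives its absolute configuration. It is the one step without direct precedent.

11 to 10 and 9 to 8. The stilbene 11 is the pivalate of commercial pterostilbene 10. The diazo dione 9 comes from the dione 8 by diazo transfer to its acidic C2.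

8 to 3 + 4, and 3 to 1 + 2. The 5-substituted dione 8 is opened by the classical Michael–Claisen disconnection into the enone 3 and diethyl malonate 4, which supplies C2 and one carbonyl carbon. The enone 3 is cut at its C=C bond into the aldehyde 1 and the acetonyl ylide 2. A stabilised ylide is chosen over an acetone aldol because 1 is enolisable and would self-condense.

**Alternatives that were turned down**

Alternative 1: conjunctive three-component coupling.
- Disconnection: the C3–C3a bond and the bond from C2 to its aryl group, so that the central two-carbon unit is assembled from the styrylboronate A1, the aryllithium A2 and the ring A triflate A3.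
- Forward key step: A1 and A2 form a boron ate complex. An arylpalladium species from A3, bearing a chiral bisphosphine, activates the alkene; the anisyl group shifts from boron to the neighbouring carbon while ring A is delivered to the other carbon, giving the boronic ester A4 with both centres set. O1–C2 still has to be made by C–B oxidation, release of one ortho oxygen of ring A and closure.
- For: it is convergent, and ligand-controlled conjunctive coupling has broad precedent for alkenyl boronates and aryl triflates. On absolute control at C3 it stands on firmer ground than step 5 of the chosen route.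
- Against: A3 is electron-rich and substituted at both ortho positions, and it must approach a β-aryl alkenyl boronate, so the coupling is attempted at its most hindered. One of two equivalent ortho methoxy groups must later be freed in the presence of three other methyl ethers. The ring closure occurs at a 4-methoxybenzylic carbon with SN1 character, so the C2 configuration made in the key step is not used. At least four steps follow A4.
- Comparison: the chosen strategy offers the ring A oxygen already in place as a dione oxygen, ring closure inside the key step, and no hindered aryl coupling.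

Alternative 2: aryne insertion into an epoxide C–O bond.
- Disconnection: C7a–O1 and C3a–C3, the two bonds from ring A to the dihydrofuran. Ring A comes from the silyl aryl triflate A5 as aryne precursor; C2, C3 and O1 come from the enantiopure trans-epoxide A6.
- Forward key step: fluoride releases the aryne from A5. The epoxide oxygen of A6 adds to the aryne carbon remote from the methoxy group, and the aryl anion then bonds to the epoxide carbon bearing the 3,5-dimethoxyphenyl ring, giving A7.
- For: it is the shortest route, ring A is aromatic from the start, and enantiopure trans-stilbene oxides are reliably accessible. The C2–O bond is never broken, so C2 would carry the absolute configuration. On step count and on the source of chirality this alternative is stronger than the chosen route.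
- Against: the aryl anion cannot displace the oxonium oxygen from the rear, because that oxygen belongs to the ring being formed (a 5-endo-tet geometry). The C3–O bond must therefore ionise first, at the carbon whose aryl group is least able to carry positive charge. Such a cation has easier outlets: hydride shift to a deoxybenzoin, proton loss, or protonation of the aryl anion. C3 would be set only by trans-selective recombination, and A5 is a 1,2,3,5-tetrasubstituted arene needing its own synthesis.
- Comparison: the chosen strategy also passes through a benzylic cation, but at the carbon carrying the para-oxygenated ring, and C3 is untouched. It pays for this with the steps that adjust the oxidation level of ring A.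

Alternative 3: flavanone ring contraction.
- Disconnection: the C3–C3a bond, made by a 1,2-shift. The dihydrobenzofuran is derived from the six-membered pyranone of the flavanone A8.
- Forward key step: a hypervalent iodine oxidant in acidic orthoformate attacks the enol ether of A8 at C3. The ring A carbon migrates from the carbonyl carbon to C3 as the iodoarene leaves, and the former carbonyl carbon ends up as a methyl ester on C3 of the trans product A9.
- For: the rearrangement has direct precedent on flavanones with trans outcome, enantioenriched flavanones are known, and ring A is aromatic throughout. In precedent for the key step it is stronger than the chosen route.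
- Against: A9 carries an ester where the target needs the 3,5-dihydroxyphenyl ring. Replacing a carboxylate by an aryl group at a stereogenic benzylic carbon means a decarboxylative arylation through a C3 radical, or building the resorcinol ring from scratch. This adds several steps and again leaves C3 to substrate control. The C2 centre of A8 can also racemise by retro-oxa-Michael opening in the acidic medium.
- Comparison: the chosen strategy brings both aryl groups in with one commercial stilbene, and nothing has to be attached to C3 after the ring is formed.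

Key step: step 6

Assumption: one enantiomer of Rh2(PTTL)4 in step 5 is taken to give the (1S,2S)-cyclopropane; a test reaction shows which.

**Route**

Step 1
Reactants: 1 3-(4-methoxyphenyl)propanal; 2 1-(triphenyl-λ5-phosphanylidene)propan-2-one
Product: 3 (E)-6-(4-methoxyphenyl)hex-3-en-2-one
Conditions: PhMe, 80 °C
Reagents that add atoms: none
Why: Wittig olefination with a ketone-stabilised ylide, which reacts only with the aldehyde and should give the (E)-enone; it avoids the self-condensation that an aldol reaction of this enolisable aldehyde would risk.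

Step 2
Reactants: 3 (E)-6-(4-methoxyphenyl)hex-3-en-2-one; 4 diethyl malonate
Product: 8 5-[2-(4-methoxyphenyl)ethyl]cyclohexane-1,3-dione, via Michael adduct 5 (not isolated), via cyclic keto ester 6 (not isolated), via keto acid 7 (not isolated)
Conditions: NaOEt, EtOH, reflux; then aq. NaOH, reflux; then aq. HCl (pH 1), reflux
Reagents that add atoms: none
Why: Michael addition of sodiomalonate to the enone, intramolecular Claisen acylation of the methyl ketone enolate by one ester group, then saponification and decarboxylation of the β-keto acid; this is the standard annulation to 5-substituted cyclohexane-1,3-diones, and the aryl methyl ether is inert to it.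

Step 3
Reactants: 8 5-[2-(4-methoxyphenyl)ethyl]cyclohexane-1,3-dione
Product: 9 2-diazo-5-[2-(4-methoxyphenyl)ethyl]cyclohexane-1,3-dione
Conditions: 4-acetamidobenzenesulfonyl azide, Et3N, MeCN, 0 → 25 °C
Reagents that add atoms: 4-acetamidobenzenesulfonyl azide, CC(=O)Nc1ccc(cc1)S(=O)(=O)N=[N+]=[N-]
Why: Regitz diazo transfer from a sulfonyl azide to the highly acidic C2 of a cyclic 1,3-dione under amine base.

Step 4
Reactants: 10 pterostilbene, 4-[(E)-2-(3,5-dimethoxyphenyl)ethenyl]phenol
Product: 11 4-[(E)-2-(3,5-dimethoxyphenyl)ethenyl]phenyl 2,2-dimethylpropanoate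
Conditions: pivaloyl chloride, Et3N, DMAP (cat.), CH2Cl2, 0 → 25 °C
Reagents that add atoms: pivaloyl chloride, CC(C)(C)C(Cl)=O
Why: Acylation of the phenol; the pivalate makes the para oxygen a weak donor so that the cyclopropane of step 5 can be isolated yet still ionises at this benzylic carbon in step 6, and it should withstand carbene transfer, Lewis acids and LDA at low temperature.

Step 5
Reactants: 9 2-diazo-5-[2-(4-methoxyphenyl)ethyl]cyclohexane-1,3-dione; 11 4-[(E)-2-(3,5-dimethoxyphenyl)ethenyl]phenyl 2,2-dimethylpropanoate
Product: 12 4-[(1S,2S)-2-(3,5-dimethoxyphenyl)-6-[2-(4-methoxyphenyl)ethyl]-4,8-dioxospiro[2.5]octan-1-yl]phenyl 2,2-dimethylpropanoate (trans-diaryl cyclopropane, both C6 epimers)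
Conditions: Rh2(PTTL)4 (2 mol%) of the handedness that delivers (1S,2S)-12, PhCF3, 25 → 40 °C, slow addition of 9 (1.5 equiv)
Reagents that add atoms: none
Why: Proposed new method: Rh2(PTTL)4 should turn 9 into an electrophilic diacyl rhodium carbene that adds to the stilbene C=C in an asynchronous but stereospecific [2+1] step, the first bond forming at the carbon bearing the 3,5-dimethoxyphenyl group while positive charge builds next to the acyloxyphenyl ring, so that the trans geometry of 11 is carried into 12 and the chiral carboxylate pocket of the catalyst selects the alkene face and sets both cyclopropane centres together; the closest known reactions are the enantioselective cyclopropanation of styrenes with cyclic diacceptor diazo compounds or their iodonium ylides under Rh2(PTTL)4 or Rh2(NTTL)4 and the racemic transfer of malonate carbenes to trans-1-arylpropenes, whereas enantioselective transfer of a cyclic 1,3-dione carbene to a trans-1,2-diarylethene has not been shown; the remote C6 centre is not expected to be controlled, and any 12 that ring-expands in the flask is simply 14.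

Step 6
Reactants: 12 4-[(1S,2S)-2-(3,5-dimethoxyphenyl)-6-[2-(4-methoxyphenyl)ethyl]-4,8-dioxospiro[2.5]octan-1-yl]phenyl 2,2-dimethylpropanoate (both C6 epimers)
Product: 14 4-[(2S,3S)-3-(3,5-dimethoxyphenyl)-6-[2-(4-methoxyphenyl)ethyl]-4-oxo-2,3,4,5,6,7-hexahydro-1-benzofuran-2-yl]phenyl 2,2-dimethylpropanoate (both C6 epimers), via ring-opened zwitterion 13 (not isolated)
Conditions: Sc(OTf)3 (10 mol%), CH2Cl2 (dilute), 0 → 25 °C
Reagents that add atoms: none
Why: Cloke–Wilson rearrangement of a donor–acceptor cyclopropane, the known Lewis-acid ring expansion of 1-aryl spiro[2.5]octane-4,8-diones to 2-aryl tetrahydrobenzofuran-4-ones, applied here to a 1,2-diaryl member. Sc(OTf)3 chelates the 1,3-dione, the strained bond between the spiro carbon and the carbon bearing the 4-(pivaloyloxy)phenyl group ionises, and the zwitterion 13 (benzylic cation paired with the scandium dione enolate) results. The enolate oxygen then bonds to the cationic carbon and closes the dihydrofuran ring by forming O1–C2. A concerted displacement would be a 5-endo-tet process, because the departing carbon C3a is a member of the ring being made, so the closure is stepwise: ionisation, then five-membered cation–enolate collapse through oxygen with the enolate C7a=C3a bond inside the new ring. C3 takes no part in bond breaking or making and keeps the S configuration from step 5. C2 is set by substrate control: the planar cation is captured on the face that puts the C2 aryl group anti to the C3 aryl group, and since the Lewis acid can reopen C2–O1 any cis isomer should drain to the more stable trans isomer, so the configuration of that carbon in 12 is immaterial. The step needs cleavage at the correct benzylic carbon, which is secured because the para acyloxy oxygen stabilises the cation by resonance whereas the two meta methoxy groups of the other ring offer no resonance stabilisation and withdraw inductively. Both C6 epimers should react alike, and dilution keeps the cation from being intercepted by the electron-rich rings of a second molecule.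

Step 7
Reactants: 14 4-[(2S,3S)-3-(3,5-dimethoxyphenyl)-6-[2-(4-methoxyphenyl)ethyl]-4-oxo-2,3,4,5,6,7-hexahydro-1-benzofuran-2-yl]phenyl 2,2-dimethylpropanoate (both C6 epimers)
Product: 17 4-[(2S,3S)-3-(3,5-dimethoxyphenyl)-4-hydroxy-6-[2-(4-methoxyphenyl)ethyl]-2,3-dihydro-1-benzofuran-2-yl]phenyl 2,2-dimethylpropanoate, via lithium dienolate 15 (not isolated), via dienone 16 (not isolated)
Conditions: LDA, THF, −78 °C; then N-tert-butylbenzenesulfinimidoyl chloride, −78 → 0 °C; aq. NH4Cl
Reagents that add atoms: none
Why: Kinetic deprotonation of the vinylogous ester at C5 and dehydrogenation of the lithium enolate with the sulfinimidoyl chloride (Mukaiyama dehydrogenation) should give the cross-conjugated dienone 16, which tautomerises to the phenol; C6 becomes sp2, so both C6 epimers converge, and C2 and C3 are not touched. No electrophilic halogen or quinone oxidant is present, so the electron-rich rings are not brominated and the dihydrofuran is not dehydrogenated to the benzofuran.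

Step 8
Reactants: 17 4-[(2S,3S)-3-(3,5-dimethoxyphenyl)-4-hydroxy-6-[2-(4-methoxyphenyl)ethyl]-2,3-dihydro-1-benzofuran-2-yl]phenyl 2,2-dimethylpropanoate
Product: 18 4-[(2S,3S)-3-(3,5-dihydroxyphenyl)-4-hydroxy-6-[2-(4-hydroxyphenyl)ethyl]-2,3-dihydro-1-benzofuran-2-yl]phenyl 2,2-dimethylpropanoate
Conditions: BBr3 (excess), CH2Cl2, −78 → 0 °C; then H2O
Reagents that add atoms: none
Why: Lewis-acid cleavage of the three aryl methyl ethers (oxygen complexation, bromide attack on methyl); the pivalate is kept on purpose because a 4-acyloxyphenyl group is a poor cation stabiliser and so shields the benzylic C2–O1 bond from heterolysis. If that bond did open reversibly, reclosure trans to the intact C3 centre would return the same stereoisomer.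

Step 9
Reactants: 18 4-[(2S,3S)-3-(3,5-dihydroxyphenyl)-4-hydroxy-6-[2-(4-hydroxyphenyl)ethyl]-2,3-dihydro-1-benzofuran-2-yl]phenyl 2,2-dimethylpropanoate
Product: 19 5-[(2S,3S)-4-hydroxy-2-(4-hydroxyphenyl)-6-[2-(4-hydroxyphenyl)ethyl]-2,3-dihydro-1-benzofuran-3-yl]benzene-1,3-diol (target)
Conditions: NaOMe, degassed MeOH, argon, 0 → 25 °C; then aq. HCl
Reagents that add atoms: none
Why: Transesterification of the hindered aryl ester by methoxide releases the last phenol; basic methanolysis is the usual way to unmask polyphenol esters, and exclusion of air protects the product.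

**Compound list**

1 | 3-(4-methoxyphenyl)propanal | COc1ccc(CCC=O)cc1 | starting material
2 | 1-(triphenyl-λ5-phosphanylidene)propan-2-one | CC(=O)C=P(c1ccccc1)(c1ccccc1)c1ccccc1 | starting material
3 | (E)-6-(4-methoxyphenyl)hex-3-en-2-one | COc1ccc(CC/C=C/C(C)=O)cc1 | intermediate
4 | diethyl malonate | CCOC(=O)CC(=O)OCC | starting material
5 | diethyl 2-[1-(4-methoxyphenyl)-5-oxohexan-3-yl]propanedioate (Michael adduct, racemic) | CCOC(=O)C(C(=O)OCC)C(CCc1ccc(OC)cc1)CC(C)=O | intermediate (not isolated)
6 | ethyl 6-[2-(4-methoxyphenyl)ethyl]-2,4-dioxocyclohexane-1-carboxylate (present as its sodium enolate) | CCOC(=O)C1C(=O)CC(=O)CC1CCc2ccc(OC)cc2 | intermediate (not isolated)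
7 | 6-[2-(4-methoxyphenyl)ethyl]-2,4-dioxocyclohexane-1-carboxylic acid | OC(=O)C1C(=O)CC(=O)CC1CCc2ccc(OC)cc2 | intermediate (not isolated)
8 | 5-[2-(4-methoxyphenyl)ethyl]cyclohexane-1,3-dione | O=C1CC(CCc2ccc(OC)cc2)CC(=O)C1 | intermediate
9 | 2-diazo-5-[2-(4-methoxyphenyl)ethyl]cyclohexane-1,3-dione | O=C1CC(CCc2ccc(OC)cc2)CC(=O)C1=[N+]=[N-] | intermediate
10 | pterostilbene, 4-[(E)-2-(3,5-dimethoxyphenyl)ethenyl]phenol | COc1cc(/C=C/c2ccc(O)cc2)cc(OC)c1 | starting material
11 | 4-[(E)-2-(3,5-dimethoxyphenyl)ethenyl]phenyl 2,2-dimethylpropanoate | COc1cc(/C=C/c2ccc(OC(=O)C(C)(C)C)cc2)cc(OC)c1 | intermediate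
12 | 4-[(1S,2S)-2-(3,5-dimethoxyphenyl)-6-[2-(4-methoxyphenyl)ethyl]-4,8-dioxospiro[2.5]octan-1-yl]phenyl 2,2-dimethylpropanoate (both C6 epimers) | O=C1CC(CCc2ccc(OC)cc2)CC(=O)C13[C@H](c2ccc(OC(=O)C(C)(C)C)cc2)[C@H]3c2cc(OC)cc(OC)c2 | intermediate (precursor of the key step)
13 | 2-{(1S)-1-(3,5-dimethoxyphenyl)-2-[4-(pivaloyloxy)phenyl]ethan-2-ylium-1-yl}-5-[2-(4-methoxyphenyl)ethyl]-3-oxocyclohex-1-en-1-olate (zwitterion, scandium-bound in the flask) | COc1cc(cc(OC)c1)[C@H]([CH+]c1ccc(OC(=O)C(C)(C)C)cc1)C1=C([O-])CC(CCc2ccc(OC)cc2)CC1=O | intermediate (not isolated)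
14 | 4-[(2S,3S)-3-(3,5-dimethoxyphenyl)-6-[2-(4-methoxyphenyl)ethyl]-4-oxo-2,3,4,5,6,7-hexahydro-1-benzofuran-2-yl]phenyl 2,2-dimethylpropanoate (both C6 epimers) | COc1ccc(CCC2CC(=O)C3=C(C2)O[C@H](c2ccc(OC(=O)C(C)(C)C)cc2)[C@H]3c2cc(OC)cc(OC)c2)cc1 | intermediate (product of the key step)
15 | lithium (2S,3S)-3-(3,5-dimethoxyphenyl)-6-[2-(4-methoxyphenyl)ethyl]-2-[4-(pivaloyloxy)phenyl]-2,3,6,7-tetrahydro-1-benzofuran-4-olate | COc1ccc(CCC2C=C(O[Li])C3=C(C2)O[C@H](c2ccc(OC(=O)C(C)(C)C)cc2)[C@H]3c2cc(OC)cc(OC)c2)cc1 | intermediate (not isolated)
16 | 4-[(2S,3S)-3-(3,5-dimethoxyphenyl)-6-[2-(4-methoxyphenyl)ethyl]-4-oxo-2,3,4,7-tetrahydro-1-benzofuran-2-yl]phenyl 2,2-dimethylpropanoate | COc1ccc(CCC2=CC(=O)C3=C(C2)O[C@H](c2ccc(OC(=O)C(C)(C)C)cc2)[C@H]3c2cc(OC)cc(OC)c2)cc1 | intermediate (not isolated)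
17 | 4-[(2S,3S)-3-(3,5-dimethoxyphenyl)-4-hydroxy-6-[2-(4-methoxyphenyl)ethyl]-2,3-dihydro-1-benzofuran-2-yl]phenyl 2,2-dimethylpropanoate | COc1ccc(CCc2cc(O)c3c(c2)O[C@H](c2ccc(OC(=O)C(C)(C)C)cc2)[C@H]3c2cc(OC)cc(OC)c2)cc1 | intermediate
18 | 4-[(2S,3S)-3-(3,5-dihydroxyphenyl)-4-hydroxy-6-[2-(4-hydroxyphenyl)ethyl]-2,3-dihydro-1-benzofuran-2-yl]phenyl 2,2-dimethylpropanoate | Oc1ccc(CCc2cc(O)c3c(c2)O[C@H](c2ccc(OC(=O)C(C)(C)C)cc2)[C@H]3c2cc(O)cc(O)c2)cc1 | intermediate
19 | 5-[(2S,3S)-4-hydroxy-2-(4-hydroxyphenyl)-6-[2-(4-hydroxyphenyl)ethyl]-2,3-dihydro-1-benzofuran-3-yl]benzene-1,3-diol | Oc1ccc(CCc2cc(O)c3c(c2)O[C@H](c2ccc(O)cc2)[C@H]3c2cc(O)cc(O)c2)cc1 | target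

**Step count and risk**

Total step count: 9. Longest linear sequence: 8 steps (steps 1, 2, 3, 5, 6, 7, 8, 9); the stilbene branch (step 4) joins at step 5.

Step 5 (bears the label). What is most likely to go wrong is slow carbene transfer to the conjugated trans-disubstituted alkene. Carbene dimerisation or electrophilic attack of the carbene on the 3,5-dimethoxyphenyl ring could then take over, and the catalyst may discriminate the two alkene faces poorly. Fallback, by known chemistry and with resolution in place of asymmetric catalysis; it gives up the cyclopropane. Setting out from 8 and 11, Mn(OAc)3 in AcOH at 60 °C effects the oxidative annulation of the dione with the stilbene. The dione radical adds to the alkene carbon bearing the 3,5-dimethoxyphenyl group, the benzylic radical is oxidised, and the dione oxygen closes on it. This gives the racemic trans-hexahydrobenzofuranone F1. Dehydrogenation as in step 7 gives the racemic phenol F2. Preparative chromatography on a chiral stationary phase separates it into 17, where the route is rejoined, and the (2R,3R)-phenol F3, which is discarded.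

Step 6 (key step). The likely failures are:
- competing ionisation toward the other benzylic carbon, or sluggish opening because the acyloxy donor is weak;
- interception of the cation by an electron-rich ring of a second molecule;
- proton loss from C3 of 13, which would erode the configuration at C3.

Fallback: the ring is opened by a phenoxide push instead of by a Lewis acid. Setting out from 12, NaOMe in MeOH cleaves the pivalate. The phenoxide expels the dione enolate and gives the para-quinone methide enolate F4, which is not isolated. Its enolate oxygen adds back to the exocyclic carbon in a 5-exo-trig oxa-1,6-addition to give the trans phenol F5. Re-acylation of F5 with pivaloyl chloride and Et3N returns 14. Only the ring carrying the para oxygen can form the quinone methide, so the regiochemistry no longer rests on relative cation stability.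

Step 7. The likely failures are attack of the amide base on the aryl pivalate, or sulfenylation of the enolate without elimination, since the hydrogen to be removed at C6 is tertiary. Fallback without strong base: setting out from 14, CuBr2 in EtOAc/CHCl3 at reflux brominates C5 to give the bromo ketone F6, and Li2CO3/LiBr in DMF at 120 °C eliminates HBr; tautomerisation gives 17. Bromination of the dimethoxyphenyl ring has to be held back by limiting the reagent and the reaction time.

Step 8. The likely failures are Lewis-acid heterolysis of C2–O1 followed by Friedel–Crafts oligomerisation, or incomplete cleavage that leaves partly methylated material. Fallback, nucleophilic instead of electrophilic dealkylation: setting out from 17, sodium ethanethiolate in DMF at 120–130 °C removes the three methyl groups by SN2 attack at methyl and the pivaloyl group by acyl transfer in the same operation. The sequence returns to the route at 19 and passes through no new compound F0.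

**Further compounds**

F1 | step 5 | racemic trans 4-[3-(3,5-dimethoxyphenyl)-6-[2-(4-methoxyphenyl)ethyl]-4-oxo-2,3,4,5,6,7-hexahydro-1-benzofuran-2-yl]phenyl 2,2-dimethylpropanoate, (2S,3S) and (2R,3R), both C6 epimers | COc1ccc(CCC2CC(=O)C3=C(C2)O[C@H](c2ccc(OC(=O)C(C)(C)C)cc2)[C@H]3c2cc(OC)cc(OC)c2)cc1.COc1ccc(CCC2CC(=O)C3=C(C2)O[C@@H](c2ccc(OC(=O)C(C)(C)C)cc2)[C@@H]3c2cc(OC)cc(OC)c2)cc1
F2 | step 5 | racemic trans 4-[3-(3,5-dimethoxyphenyl)-4-hydroxy-6-[2-(4-methoxyphenyl)ethyl]-2,3-dihydro-1-benzofuran-2-yl]phenyl 2,2-dimethylpropanoate, (2S,3S) and (2R,3R) | COc1ccc(CCc2cc(O)c3c(c2)O[C@H](c2ccc(OC(=O)C(C)(C)C)cc2)[C@H]3c2cc(OC)cc(OC)c2)cc1.COc1ccc(CCc2cc(O)c3c(c2)O[C@@H](c2ccc(OC(=O)C(C)(C)C)cc2)[C@@H]3c2cc(OC)cc(OC)c2)cc1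
F3 | step 5 | 4-[(2R,3R)-3-(3,5-dimethoxyphenyl)-4-hydroxy-6-[2-(4-methoxyphenyl)ethyl]-2,3-dihydro-1-benzofuran-2-yl]phenyl 2,2-dimethylpropanoate | COc1ccc(CCc2cc(O)c3c(c2)O[C@@H](c2ccc(OC(=O)C(C)(C)C)cc2)[C@@H]3c2cc(OC)cc(OC)c2)cc1
F4 | step 6 | sodium 2-[(1S)-1-(3,5-dimethoxyphenyl)-2-(4-oxocyclohexa-2,5-dien-1-ylidene)ethyl]-5-[2-(4-methoxyphenyl)ethyl]-3-oxocyclohex-1-en-1-olate (para-quinone methide, not isolated) | O=C1C=CC(=C[C@@H](c2cc(OC)cc(OC)c2)C2=C([O-])CC(CCc3ccc(OC)cc3)CC2=O)C=C1.[Na+]
F5 | step 6 | (2S,3S)-3-(3,5-dimethoxyphenyl)-2-(4-hydroxyphenyl)-6-[2-(4-methoxyphenyl)ethyl]-3,5,6,7-tetrahydro-1-benzofuran-4(2H)-one (both C6 epimers) | COc1ccc(CCC2CC(=O)C3=C(C2)O[C@H](c2ccc(O)cc2)[C@H]3c2cc(OC)cc(OC)c2)cc1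
F6 | step 7 | 4-[(2S,3S)-5-bromo-3-(3,5-dimethoxyphenyl)-6-[2-(4-methoxyphenyl)ethyl]-4-oxo-2,3,4,5,6,7-hexahydro-1-benzofuran-2-yl]phenyl 2,2-dimethylpropanoate (mixture of C5/C6 diastereomers) | COc1ccc(CCC2C(Br)C(=O)C3=C(C2)O[C@H](c2ccc(OC(=O)C(C)(C)C)cc2)[C@H]3c2cc(OC)cc(OC)c2)cc1
F0 | step 8 | none | none
A1 | alternative 1 | 2-[(E)-2-(3,5-dimethoxyphenyl)ethenyl]-4,4,5,5-tetramethyl-1,3,2-dioxaborolane | COc1cc(/C=C/B2OC(C)(C)C(C)(C)O2)cc(OC)c1
A2 | alternative 1 | (4-methoxyphenyl)lithium | [Li]c1ccc(OC)cc1
A3 | alternative 1 | 2,6-dimethoxy-4-[2-(4-methoxyphenyl)ethyl]phenyl trifluoromethanesulfonate | COc1ccc(CCc2cc(OC)c(OS(=O)(=O)C(F)(F)F)c(OC)c2)cc1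
A4 | alternative 1 | 2-[(1S,2S)-2-(3,5-dimethoxyphenyl)-2-{2,6-dimethoxy-4-[2-(4-methoxyphenyl)ethyl]phenyl}-1-(4-methoxyphenyl)ethyl]-4,4,5,5-tetramethyl-1,3,2-dioxaborolane | COc1ccc(CCc2cc(OC)c([C@@H]([C@H](B3OC(C)(C)C(C)(C)O3)c3ccc(OC)cc3)c3cc(OC)cc(OC)c3)c(OC)c2)cc1
A5 | alternative 2 | 3-methoxy-5-[2-(4-methoxyphenyl)ethyl]-2-(trimethylsilyl)phenyl trifluoromethanesulfonate | COc1ccc(CCc2cc(OC)c([Si](C)(C)C)c(OS(=O)(=O)C(F)(F)F)c2)cc1
A6 | alternative 2 | 4-[(2R,3R)-3-(3,5-dimethoxyphenyl)oxiran-2-yl]phenyl trifluoromethanesulfonate | FC(F)(F)S(=O)(=O)Oc1ccc(cc1)[C@H]1O[C@@H]1c1cc(OC)cc(OC)c1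
A7 | alternative 2 | 4-[(2S,3S)-3-(3,5-dimethoxyphenyl)-4-methoxy-6-[2-(4-methoxyphenyl)ethyl]-2,3-dihydro-1-benzofuran-2-yl]phenyl trifluoromethanesulfonate | COc1ccc(CCc2cc(OC)c3c(c2)O[C@H](c2ccc(OS(=O)(=O)C(F)(F)F)cc2)[C@H]3c2cc(OC)cc(OC)c2)cc1
A8 | alternative 3 | (2S)-7-[2-(4-methoxyphenyl)ethyl]-4-oxo-2-[4-(pivaloyloxy)phenyl]-3,4-dihydro-2H-1-benzopyran-5-yl 2,2-dimethylpropanoate | COc1ccc(CCc2cc(OC(=O)C(C)(C)C)c3C(=O)C[C@@H](c4ccc(OC(=O)C(C)(C)C)cc4)Oc3c2)cc1
A9 | alternative 3 | methyl (2S,3S)-6-[2-(4-methoxyphenyl)ethyl]-4-(pivaloyloxy)-2-[4-(pivaloyloxy)phenyl]-2,3-dihydro-1-benzofuran-3-carboxylate | COc1ccc(CCc2cc(OC(=O)C(C)(C)C)c3c(c2)O[C@H](c2ccc(OC(=O)C(C)(C)C)cc2)[C@H]3C(=O)OC)cc1
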